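**Plan**

Ring letters: A = terminal 3,5-dihydroxyphenoxy ring; B = next ring, C-linked to B′; C = 2,6-dihydroxy-1,4-dioxy ring; D = central ring; E and F = the two identical rings on D, C-linked to E′ and F′.
Enabling feature: ring D has oxygen at D1 and D4 (para) and aryloxy groups at D2 and D6, so it is a 2,6-bis(aryloxy)hydroquinone. This is the reduced form of a quinone whose C2 and C6 can be loaded by displacing the chlorides of 2,6-dichloro-1,4-benzoquinone.
Cuts: all O–CH3 bonds, then C4–O(D1), then D2–O and D6–O together; in the other half A–O(B1), B5–B′ and B4–O(C1); in the E–E′ unit the biaryl bond E5–E′.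
Forward: the E–E′ phenol (bromination, Suzuki, Baeyer–Villiger) is added twice to the dichloroquinone, followed by reduction and D4 silylation. Separately the C–O–B ether is made, then B′ (Suzuki), A (Ullmann) and a C4 boronic acid (C–H borylation). The halves are joined by Chan–Lam–Evans coupling, then desilylated and demethylated. All nine rings are bought; ring D is aromatised by reduction.
Stereochemistry: none to set. There is no stereocentre, and no biaryl axis is stereogenic because B′, E′ and F′ are symmetric about their axes.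

Key step: step 4

Assumption: 4-bromo-2,6-dimethoxybenzaldehyde is taken as a catalogue compound, like the other starting materials; methyl ethers serve as the only permanent protecting group.

**Step 1**
Reactants: 1 2,4,6-trimethoxybenzaldehyde
Product: 2 3-bromo-2,4,6-trimethoxybenzaldehyde
Conditions: NBS (1.0 equiv), MeCN, 0 °C to rt
Reagents that add atoms: N-bromosuccinimide, O=C1CCC(=O)N1Br
Why: Electrophilic aromatic bromination, in which C3 and C5 are equivalent and ortho/para to three methoxy groups, while the first bromine and the formyl group slow a second substitution.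

**Step 2**
Reactants: 2 3-bromo-2,4,6-trimethoxybenzaldehyde; 3 2,4,6-trimethoxyphenylboronic acid (1.5–2 equiv)
Product: 4 2,2′,4,4′,6,6′-hexamethoxybiphenyl-3-carbaldehyde
Conditions: Pd(OAc)2 (5 mol %), SPhos (10 mol %), K3PO4, toluene/H2O, 100 °C, Ar
Reagents that add atoms: none
Why: Suzuki–Miyaura coupling with a bulky dialkylbiarylphosphine, the ligand class established for tetra-ortho-substituted biaryls, where the formyl group eases oxidative addition of zerovalent palladium into the crowded C–Br bond and excess 3 offsets protodeboronation.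

**Step 3**
Reactants: 4 2,2′,4,4′,6,6′-hexamethoxybiphenyl-3-carbaldehyde
Product: 6 2,2′,4,4′,6,6′-hexamethoxybiphenyl-3-ol (E–E′ phenol; 2,4,6-trimethoxy-3-(2,4,6-trimethoxyphenyl)phenol), via aryl formate 5 (not isolated)
Conditions: mCPBA, CH2Cl2, 0 °C to rt; aq. NaHCO3 wash; then K2CO3 (cat.), MeOH, rt, Ar
Reagents that add atoms: m-chloroperbenzoic acid, O=C(OO)c1cccc(Cl)c1
Why: Baeyer–Villiger oxidation of an electron-rich benzaldehyde (Dakin-type outcome), in which the trialkoxyaryl group migrates, the formate shields the oxidation-prone phenol until the peracid is gone, and mild methanolysis then frees it.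

**Step 4**
Reactants: 6 2,2′,4,4′,6,6′-hexamethoxybiphenyl-3-ol (2.1 equiv); 7 2,6-dichloro-1,4-benzoquinone
Product: 9 2,6-bis[(2,2′,4,4′,6,6′-hexamethoxybiphenyl-3-yl)oxy]-1,4-benzoquinone, via monochloroquinone 8 (not isolated)
Conditions: K2CO3 (dried, powdered), 4 Å MS, dry MeCN, 0 °C to rt, Ar, dark
Reagents that add atoms: none
Why: The potassium phenoxide of 6 attacks through oxygen at C2 of 7, a carbon that bears chlorine and lies β to the C4 carbonyl, the enolate so formed expels chloride to restore the quinone as 8, and the same addition–elimination at C6 gives 9. The closest known reaction type is the vinylogous acyl substitution by which halo-1,4-benzoquinones and halonaphthoquinones are converted into aryloxyquinones with phenols and carbonate bases. No ring closes and no stereocentre is formed; two C–O bonds (D2–O and D6–O) are made. Site selectivity for C2/C6 over C3/C5 is needed and is secured by the leaving groups: only attack at a C–Cl carbon can finish at the quinone oxidation level, whereas an adduct at C–H can merely revert or wait for an oxidant, which is kept scarce by using no excess of 7. O- versus C-attack of the ambident phenoxide is settled by ring E itself, whose two ortho carbons and para carbon all carry methoxy groups. The crowding around the phenoxide oxygen counts for little because the accepting carbon is a flat sp2 centre next to a C–H, and dry, cold, oxygen-free conditions are chosen to hold back electron transfer from the electron-rich phenoxide to the quinone.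

**Step 5**
Reactants: 9 2,6-bis[(2,2′,4,4′,6,6′-hexamethoxybiphenyl-3-yl)oxy]-1,4-benzoquinone
Product: 10 2,6-bis[(2,2′,4,4′,6,6′-hexamethoxybiphenyl-3-yl)oxy]benzene-1,4-diol
Conditions: Na2S2O4, THF/H2O, rt, Ar; used at once
Reagents that add atoms: none
Why: Dithionite reduction of a quinone to its hydroquinone, a standard two-electron aromatisation that leaves aryl ethers untouched and also collects any material already reduced by redox exchange in step 4.

**Step 6**
Reactants: 10 2,6-bis[(2,2′,4,4′,6,6′-hexamethoxybiphenyl-3-yl)oxy]benzene-1,4-diol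
Product: 11 2,6-bis[(2,2′,4,4′,6,6′-hexamethoxybiphenyl-3-yl)oxy]-4-(triisopropylsilyloxy)phenol
Conditions: TIPSCl (1.05 equiv), imidazole, CH2Cl2/DMF, 0 °C
Reagents that add atoms: triisopropylsilyl chloride, CC(C)[Si](Cl)(C(C)C)C(C)C
Why: Sterically governed O-silylation, in which the bulky chlorosilane under weakly basic conditions reaches the D4 hydroxyl between two C–H but not the D1 hydroxyl buried between two aryloxy groups, whereas a small alkylating agent with carbonate could be steered to D1 by its higher acidity.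

**Step 7**
Reactants: 12 2,6-dimethoxyphenol; 13 4-bromo-2,6-dimethoxybenzaldehyde
Product: 14 4-(2,6-dimethoxyphenoxy)-2,6-dimethoxybenzaldehyde
Conditions: CuI (10 mol %), picolinic acid (20 mol %), K3PO4, DMSO, 90 °C, Ar
Reagents that add atoms: none
Why: Ligand-accelerated Ullmann ether synthesis, a system established for 2,6-disubstituted phenols, applied to a bromide that has two free ortho positions and is activated by the para formyl group (forms C1–O–B4).

**Step 8**
Reactants: 14 4-(2,6-dimethoxyphenoxy)-2,6-dimethoxybenzaldehyde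
Product: 15 3-bromo-4-(2,6-dimethoxyphenoxy)-2,6-dimethoxybenzaldehyde
Conditions: NBS (1.0 equiv), MeCN, −10 to 0 °C
Reagents that add atoms: N-bromosuccinimide, O=C1CCC(=O)N1Br
Why: Electrophilic aromatic bromination, directed to the equivalent positions 3/5 of ring B because they are ortho/para to three oxygen donors (the bridging oxygen conjugates mainly with ring B, ring C being twisted out of plane), whereas the open positions of ring C profit from only two.

**Step 9**
Reactants: 15 3-bromo-4-(2,6-dimethoxyphenoxy)-2,6-dimethoxybenzaldehyde; 3 2,4,6-trimethoxyphenylboronic acid (2 equiv)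
Product: 16 4-(2,6-dimethoxyphenoxy)-2,6-dimethoxy-3-(2,4,6-trimethoxyphenyl)benzaldehyde
Conditions: Pd(OAc)2 (5 mol %), SPhos (10 mol %), K3PO4, toluene/H2O, 100 °C, Ar
Reagents that add atoms: none
Why: Suzuki–Miyaura coupling as in step 2, in which the aryloxy group can turn towards B3–H, so the bromide should be about as accessible as one flanked by two methoxy groups (forms B5–B′).

**Step 10**
Reactants: 16 4-(2,6-dimethoxyphenoxy)-2,6-dimethoxy-3-(2,4,6-trimethoxyphenyl)benzaldehyde
Product: 18 4-(2,6-dimethoxyphenoxy)-2,6-dimethoxy-3-(2,4,6-trimethoxyphenyl)phenol, via aryl formate 17 (not isolated)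
Conditions: mCPBA, CH2Cl2, 0 °C to rt; aq. NaHCO3 wash; then K2CO3 (cat.), MeOH, rt, Ar
Reagents that add atoms: m-chloroperbenzoic acid, O=C(OO)c1cccc(Cl)c1
Why: Baeyer–Villiger oxidation and methanolysis as in step 3, turning the formyl group that activated steps 7–9 into the B1 hydroxyl.

**Step 11**
Reactants: 18 4-(2,6-dimethoxyphenoxy)-2,6-dimethoxy-3-(2,4,6-trimethoxyphenyl)phenol; 19 1-bromo-3,5-dimethoxybenzene
Product: 20 1-(3,5-dimethoxyphenoxy)-4-(2,6-dimethoxyphenoxy)-2,6-dimethoxy-3-(2,4,6-trimethoxyphenyl)benzene (A–B–B′–C nonamethyl ether)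
Conditions: CuI (10 mol %), picolinic acid (20 mol %), K3PO4, DMSO, 100 °C, Ar
Reagents that add atoms: none
Why: Ligand-accelerated Ullmann ether synthesis that pairs the 2,6-dimethoxy-flanked phenol with an aryl bromide free of ortho substituents, 18 carrying no halogen that could compete.

**Step 12**
Reactants: 20 A–B–B′–C nonamethyl ether
Product: 22 [4-{4-(3,5-dimethoxyphenoxy)-3,5-dimethoxy-2-(2,4,6-trimethoxyphenyl)phenoxy}-3,5-dimethoxyphenyl]boronic acid, via pinacol boronate 21 (not isolated)
Conditions: [Ir(OMe)(cod)]2 (2.5 mol %), dtbpy (5 mol %), B2pin2, THF, 80 °C; then NaIO4, NH4OAc, acetone/H2O, rt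
Reagents that add atoms: bis(pinacolato)diboron, CC1(C)OB(OC1(C)C)B1OC(C)(C)C(C)(C)O1; water, O
Why: Sterically controlled iridium-catalysed C–H borylation followed by periodate cleavage of the pinacol ester in the same flask, C4–H of ring C being the only aromatic C–H of 20 without an ortho substituent, as in the known 5-selective borylation of 1,2,3-trisubstituted benzenes.

**Step 13**
Reactants: 11 2,6-bis[(2,2′,4,4′,6,6′-hexamethoxybiphenyl-3-yl)oxy]-4-(triisopropylsilyloxy)phenol; 22 A–B–B′–C boronic acid (1.5 equiv)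
Product: 23 henicosamethyl ether of the target with D4–O–TIPS
Conditions: Cu(OAc)2 (2 equiv), pyridine (5 equiv), 4 Å MS, CH2Cl2, dry air, rt
Reagents that add atoms: none
Why: Chan–Lam–Evans oxidative coupling, in which phenoxide and aryl group meet on copper and reductive elimination from trivalent copper forms D1–O–C4 at room temperature, a reaction type known to accept 2,6-disubstituted phenols when the boronic acid has free ortho positions and to tolerate aryl silyl ethers.

**Step 14**
Reactants: 23 henicosamethyl ether with D4–O–TIPS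
Product: 24 henicosamethyl ether of the target with free D4 hydroxyl
Conditions: TBAF, AcOH, THF, 0 °C
Reagents that add atoms: none
Why: Fluoride-induced cleavage of an aryl silyl ether, buffered with acetic acid so that the phenoxide is protonated at once.

**Step 15**
Reactants: 24 henicosamethyl ether with free D4 hydroxyl
Product: 25 CNP0117322.0 (target)
Conditions: BBr3 (about 3 equiv per OMe), CH2Cl2, −78 °C to rt, Ar; then MeOH/H2O at 0 °C; Sephadex LH-20 under inert gas
Reagents that add atoms: none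
Why: Lewis acid-mediated cleavage of aryl methyl ethers, in which bromide attacks the methyl carbon of each boron-complexed ether, while diaryl ether and biaryl bonds offer no sp3 carbon and stay intact.

**Compound list**

1 | 2,4,6-trimethoxybenzaldehyde | COc1cc(OC)c(C=O)c(OC)c1 | starting material
2 | 3-bromo-2,4,6-trimethoxybenzaldehyde | COc1cc(OC)c(C=O)c(OC)c1Br | intermediate
3 | 2,4,6-trimethoxyphenylboronic acid | COc1cc(OC)c(B(O)O)c(OC)c1 | starting material
4 | 2,2′,4,4′,6,6′-hexamethoxybiphenyl-3-carbaldehyde | COc1cc(OC)c(-c2c(OC)cc(OC)c(C=O)c2OC)c(OC)c1 | intermediate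
5 | 2,2′,4,4′,6,6′-hexamethoxybiphenyl-3-yl formate | COc1cc(OC)c(-c2c(OC)cc(OC)c(OC=O)c2OC)c(OC)c1 | intermediate
6 | 2,2′,4,4′,6,6′-hexamethoxybiphenyl-3-ol (E–E′ phenol) | Oc1c(OC)cc(OC)c(-c2c(OC)cc(OC)cc2OC)c1OC | intermediate
7 | 2,6-dichloro-1,4-benzoquinone | O=C1C=C(Cl)C(=O)C(Cl)=C1 | starting material
8 | 2-chloro-6-[(2,2′,4,4′,6,6′-hexamethoxybiphenyl-3-yl)oxy]-1,4-benzoquinone | O=C1C=C(Cl)C(=O)C(Oc2c(OC)cc(OC)c(-c3c(OC)cc(OC)cc3OC)c2OC)=C1 | intermediate
9 | 2,6-bis[(2,2′,4,4′,6,6′-hexamethoxybiphenyl-3-yl)oxy]-1,4-benzoquinone | O=C1C=C(Oc2c(OC)cc(OC)c(-c3c(OC)cc(OC)cc3OC)c2OC)C(=O)C(Oc2c(OC)cc(OC)c(-c3c(OC)cc(OC)cc3OC)c2OC)=C1 | intermediate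
10 | 2,6-bis[(2,2′,4,4′,6,6′-hexamethoxybiphenyl-3-yl)oxy]benzene-1,4-diol | Oc1cc(Oc2c(OC)cc(OC)c(-c3c(OC)cc(OC)cc3OC)c2OC)c(O)c(Oc2c(OC)cc(OC)c(-c3c(OC)cc(OC)cc3OC)c2OC)c1 | intermediate
11 | 2,6-bis[(2,2′,4,4′,6,6′-hexamethoxybiphenyl-3-yl)oxy]-4-(triisopropylsilyloxy)phenol | CC(C)[Si](Oc1cc(Oc2c(OC)cc(OC)c(-c3c(OC)cc(OC)cc3OC)c2OC)c(O)c(Oc2c(OC)cc(OC)c(-c3c(OC)cc(OC)cc3OC)c2OC)c1)(C(C)C)C(C)C | intermediate
12 | 2,6-dimethoxyphenol | COc1cccc(OC)c1O | starting material
13 | 4-bromo-2,6-dimethoxybenzaldehyde | COc1cc(Br)cc(OC)c1C=O | starting material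
14 | 4-(2,6-dimethoxyphenoxy)-2,6-dimethoxybenzaldehyde | COc1cc(Oc2c(OC)cccc2OC)cc(OC)c1C=O | intermediate
15 | 3-bromo-4-(2,6-dimethoxyphenoxy)-2,6-dimethoxybenzaldehyde | COc1cc(Oc2c(OC)cccc2OC)c(Br)c(OC)c1C=O | intermediate
16 | 4-(2,6-dimethoxyphenoxy)-2,6-dimethoxy-3-(2,4,6-trimethoxyphenyl)benzaldehyde | COc1cc(Oc2c(OC)cccc2OC)c(-c2c(OC)cc(OC)cc2OC)c(OC)c1C=O | intermediate
17 | 4-(2,6-dimethoxyphenoxy)-2,6-dimethoxy-3-(2,4,6-trimethoxyphenyl)phenyl formate | COc1cc(Oc2c(OC)cccc2OC)c(-c2c(OC)cc(OC)cc2OC)c(OC)c1OC=O | intermediate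
18 | 4-(2,6-dimethoxyphenoxy)-2,6-dimethoxy-3-(2,4,6-trimethoxyphenyl)phenol | COc1cc(Oc2c(OC)cccc2OC)c(-c2c(OC)cc(OC)cc2OC)c(OC)c1O | intermediate
19 | 1-bromo-3,5-dimethoxybenzene | COc1cc(Br)cc(OC)c1 | starting material
20 | 1-(3,5-dimethoxyphenoxy)-4-(2,6-dimethoxyphenoxy)-2,6-dimethoxy-3-(2,4,6-trimethoxyphenyl)benzene | COc1cc(OC)cc(Oc2c(OC)cc(Oc3c(OC)cccc3OC)c(-c3c(OC)cc(OC)cc3OC)c2OC)c1 | intermediate
21 | pinacol ester of boronic acid 22 (Bpin at C4 of ring C) | COc1cc(OC)cc(Oc2c(OC)cc(Oc3c(OC)cc(B4OC(C)(C)C(C)(C)O4)cc3OC)c(-c3c(OC)cc(OC)cc3OC)c2OC)c1 | intermediate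
22 | [4-{4-(3,5-dimethoxyphenoxy)-3,5-dimethoxy-2-(2,4,6-trimethoxyphenyl)phenoxy}-3,5-dimethoxyphenyl]boronic acid | COc1cc(OC)cc(Oc2c(OC)cc(Oc3c(OC)cc(B(O)O)cc3OC)c(-c3c(OC)cc(OC)cc3OC)c2OC)c1 | intermediate
23 | henicosamethyl ether of the target, D4 hydroxyl as TIPS ether | COc1cc(OC)cc(Oc2c(OC)cc(Oc3c(OC)cc(Oc4c(Oc5c(OC)cc(OC)c(-c6c(OC)cc(OC)cc6OC)c5OC)cc(O[Si](C(C)C)(C(C)C)C(C)C)cc4Oc4c(OC)cc(OC)c(-c5c(OC)cc(OC)cc5OC)c4OC)cc3OC)c(-c3c(OC)cc(OC)cc3OC)c2OC)c1 | intermediate
24 | henicosamethyl ether of the target, D4 hydroxyl free | COc1cc(OC)cc(Oc2c(OC)cc(Oc3c(OC)cc(Oc4c(Oc5c(OC)cc(OC)c(-c6c(OC)cc(OC)cc6OC)c5OC)cc(O)cc4Oc4c(OC)cc(OC)c(-c5c(OC)cc(OC)cc5OC)c4OC)cc3OC)c(-c3c(OC)cc(OC)cc3OC)c2OC)c1 | intermediate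
25 | CNP0117322.0 | Oc1cc(O)cc(Oc2c(O)cc(Oc3c(O)cc(Oc4c(Oc5c(O)cc(O)c(-c6c(O)cc(O)cc6O)c5O)cc(O)cc4Oc4c(O)cc(O)c(-c5c(O)cc(O)cc5O)c4O)cc3O)c(-c3c(O)cc(O)cc3O)c2O)c1 | target

**Step count and risks**

Total step count: 15.
Longest linear sequence: 9 steps (steps 1–6, then 13–15; the branch of steps 7–12, then 13–15, is equally long).

**Step 4.**
- What may go wrong: electron transfer from the very electron-rich phenoxide to the oxidising dichloroquinone; stalling after the first substitution because the first aryloxy group damps the C4 carbonyl; and conjugate addition at C3/C5.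
- Fallback (twofold SNAr at the arene level, with a formyl group as the latent D1 oxygen): it sets out from 6. Two equivalents of 6 and commercial 2,6-difluoro-4-methoxybenzaldehyde (K2CO3, DMF, 110 °C) should give 2,6-bis[(2,2′,4,4′,6,6′-hexamethoxybiphenyl-3-yl)oxy]-4-methoxybenzaldehyde F1, both fluorides being ortho to the formyl group. Baeyer–Villiger oxidation (mCPBA, CH2Cl2) leads to the aryl formate F2. Methanolysis (K2CO3, MeOH) gives 2,6-bis[(2,2′,4,4′,6,6′-hexamethoxybiphenyl-3-yl)oxy]-4-methoxyphenol F3, in which D4 is already capped. Chan–Lam–Evans coupling of F3 with 22 under the conditions of step 13 gives the docosamethyl ether F4. BBr3 as in step 15 brings the sequence back to the route at 25, and steps 5, 6 and 14 fall away.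

**Step 13.**
- What may go wrong: slow delivery of the buried D1 phenoxide to copper, so that hydroxylation and protodeboronation of the boronic acid and copper/air oxidation of the hydroquinone monoether take over.
- Fallback (redox-neutral Ullmann coupling with an aryl iodide under inert gas): it sets out from 21, isolated after the borylation instead of being hydrolysed, and from 11. Copper-catalysed iododeboronation (CuI, 1,10-phenanthroline, KI, MeOH/H2O, air, 80 °C) delivers iodine as iodide and should therefore spare rings A and B′; it gives the ring C aryl iodide F5. F5 and 11 are then condensed with CuI, N,N-dimethylglycine and Cs2CO3 in dry dioxane at 90 °C under argon, a medium in which the carbonate is barely soluble and the TIPS ether should hold. The sequence comes back to the route at 23.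

**Step 9.**
- What may go wrong: protodeboronation of the di-ortho-methoxy boronic acid outrunning the slow transmetalation onto the crowded arylpalladium bromide, together with hydrodebromination of the substrate.
- Fallback (base-free Negishi coupling with an organozinc in place of boron): it sets out from 15. 1,3,5-Trimethoxybenzene is lithiated between two methoxy groups (n-BuLi, THF, 0 °C) to 2,4,6-trimethoxyphenyllithium F6. This is transmetalated with ZnCl2 to (2,4,6-trimethoxyphenyl)zinc chloride F7, which is coupled with 15 (Pd2(dba)3, RuPhos, THF, 60 °C). Under anhydrous conditions the arylzinc has no protonolysis channel, and the hindered, electron-rich formyl group should tolerate it. The sequence comes back to the route at 16.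

**Further compounds**

F1 | step 4 | 2,6-bis[(2,2′,4,4′,6,6′-hexamethoxybiphenyl-3-yl)oxy]-4-methoxybenzaldehyde | COc1cc(Oc2c(OC)cc(OC)c(-c3c(OC)cc(OC)cc3OC)c2OC)c(C=O)c(Oc2c(OC)cc(OC)c(-c3c(OC)cc(OC)cc3OC)c2OC)c1
F2 | step 4 | 2,6-bis[(2,2′,4,4′,6,6′-hexamethoxybiphenyl-3-yl)oxy]-4-methoxyphenyl formate | COc1cc(Oc2c(OC)cc(OC)c(-c3c(OC)cc(OC)cc3OC)c2OC)c(OC=O)c(Oc2c(OC)cc(OC)c(-c3c(OC)cc(OC)cc3OC)c2OC)c1
F3 | step 4 | 2,6-bis[(2,2′,4,4′,6,6′-hexamethoxybiphenyl-3-yl)oxy]-4-methoxyphenol | COc1cc(Oc2c(OC)cc(OC)c(-c3c(OC)cc(OC)cc3OC)c2OC)c(O)c(Oc2c(OC)cc(OC)c(-c3c(OC)cc(OC)cc3OC)c2OC)c1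
F4 | step 4 | docosamethyl ether of the target | COc1cc(OC)cc(Oc2c(OC)cc(Oc3c(OC)cc(Oc4c(Oc5c(OC)cc(OC)c(-c6c(OC)cc(OC)cc6OC)c5OC)cc(OC)cc4Oc4c(OC)cc(OC)c(-c5c(OC)cc(OC)cc5OC)c4OC)cc3OC)c(-c3c(OC)cc(OC)cc3OC)c2OC)c1
F5 | step 13 | 1-(3,5-dimethoxyphenoxy)-4-(4-iodo-2,6-dimethoxyphenoxy)-2,6-dimethoxy-3-(2,4,6-trimethoxyphenyl)benzene | COc1cc(OC)cc(Oc2c(OC)cc(Oc3c(OC)cc(I)cc3OC)c(-c3c(OC)cc(OC)cc3OC)c2OC)c1
F6 | step 9 | 2,4,6-trimethoxyphenyllithium | [Li]c1c(OC)cc(OC)cc1OC
F7 | step 9 | (2,4,6-trimethoxyphenyl)zinc chloride | COc1cc(OC)c([Zn]Cl)c(OC)c1
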